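**Plan**
- Retrosynthesis: the pyranone is opened at O1–C2 (cyclodehydration) to an acylphloroglucinol 1,3-diketone. The arene bond C4a–C5 is then cut (Claisen) to a linear C22 tetraketo methyl ester. The chain is cut between its C6 and C7 into a C6 diketo ester and a C16 β-keto ester, and the latter into a C14 acid chloride plus one acetate unit.
- Enabling feature: the benzene ring C4a–C5–C6–C7–C8–C8a carries oxygen on the alternate carbons C5, C7 and C8a, and C4a bears the 1,3-dioxygenated chain C4–C3–C2 with the C13 tail. The ring is therefore one fold of a poly-β-carbonyl chain whose ester carbon becomes C5.
- Forward order: the chain is joined first (C14 + C2, then C16 + C6), the benzene ring is closed by Claisen cyclization, and the pyranone ring is closed last by acid-catalysed dehydration.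
- Stereochemistry: the target has no stereocentre and no stereogenic double bond, so nothing has to be set or preserved.

Key step: step 3

Remark: the target is achiral, so "single enantiomer" is read as the compound as drawn; methyl 3,5-dioxohexanoate is taken as a purchasable material.

**Step 1**
Reactants: 1 tetradecanoyl chloride; 2 Meldrum's acid (2,2-dimethyl-1,3-dioxane-4,6-dione)
Product: 4 methyl 3-oxohexadecanoate, via tetradecanoyl Meldrum's acid 3 (not isolated)
Conditions: pyridine (2 equiv), CH2Cl2, 0 °C → rt; dilute HCl wash, evaporation; then MeOH, reflux
Reagents that add atoms: methanol, CO
Why: C-acylation of the strongly acidic Meldrum's acid by an acid chloride, followed by methanolysis with loss of acetone and CO2 (the Meldrum's acid β-keto ester synthesis), is a standard and reliable way to extend a fatty acid chloride by one acetate unit.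

**Step 2**
Reactants: 4 methyl 3-oxohexadecanoate; 5 methyl 3,5-dioxohexanoate
Product: 6 methyl 3,5,7,9-tetraoxodocosanoate
Conditions: 5 (2 equiv), LDA (6 equiv), THF, 0 °C; then lithium enolate of 4 (4 + LDA, 1 equiv, THF, 0 °C), 0 °C → rt; quench into ice-cold 1 M HCl
Reagents that add atoms: none
Why: The 2,4,6-trianion of 5 is nucleophilic only at its terminal C6 carbanion, and a crossed Claisen condensation of such a polyanion with the preformed metal enolate of a β-keto ester (whose acidic C2 proton is already removed) should join C6 of 5 to the ester carbon of 4 with loss of methoxide; the second equivalent of trianion acts as base for the more acidic product and is recovered as 5.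

**Step 3**
Reactants: 6 methyl 3,5,7,9-tetraoxodocosanoate
Product: 7 1-(2,4,6-trihydroxyphenyl)hexadecane-1,3-dione
Conditions: KOH (10 equiv), degassed MeOH, 0 °C → rt, Ar; then cold 2 M HCl to pH 2
Reagents that add atoms: none
Why: Excess methanolic base turns 6 into a polyenolate in which chain C6, flanked by the C5 and C7 carbonyls, acts as the carbanion; it adds to the C1 ester carbonyl, methoxide is expelled, and the resulting cyclohexane-1,3,5-trione tautomerizes at once to the phloroglucinolate, which makes the closure irreversible. The closest known reaction type is the base-induced intramolecular Claisen (Dieckmann-type) cyclization of 3,5,7-triketo esters to acylphloroglucinols, the laboratory counterpart of the chalcone-synthase fold. The carbocycle made of chain C1–C6 closes in a 6-exo-trig mode at the ester carbonyl with the enolate carbon as ring member, an allowed enolate closure, and this forms the arene bond C4a–C5 of the target. No stereocentre is created. The step needs the Claisen mode (C6 onto C1) to win over the aldol modes (C2 onto C7, C4 onto C9, C8 onto C3); this should be secured because under strongly basic conditions all four ketones are held as enolates and are poor acceptors, the ester is the only carbonyl with a leaving group, and aldol adducts can revert whereas methoxide loss followed by aromatization cannot. The product is symmetric about the acyl group, so the later pyranone closure carries no regiochemical question.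

**Step 4**
Reactants: 7 1-(2,4,6-trihydroxyphenyl)hexadecane-1,3-dione
Product: 9 5,7-dihydroxy-2-tridecyl-4H-chromen-4-one, via 2,5,7-trihydroxy-2-tridecylchroman-4-one 8 (not isolated)
Conditions: conc. HCl (cat.), AcOH, 80 °C
Reagents that add atoms: none
Why: An ortho phenol of the 2-hydroxyaryl 1,3-diketone adds to the C3 ketone to give the six-membered hemiketal, which loses water under acid to the conjugated, hydrogen-bonded chromone (the cyclodehydration that ends a Baker–Venkataraman chromone synthesis); both ortho hydroxyls are equivalent, so a single product is expected, and the transient racemic hemiketal centre is destroyed.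

**Compound list**
1 | tetradecanoyl chloride | CCCCCCCCCCCCCC(=O)Cl | starting material
2 | Meldrum's acid (2,2-dimethyl-1,3-dioxane-4,6-dione) | CC1(C)OC(=O)CC(=O)O1 | starting material
3 | tetradecanoyl Meldrum's acid, 5-(1-hydroxytetradecylidene)-2,2-dimethyl-1,3-dioxane-4,6-dione | CCCCCCCCCCCCCC(O)=C1C(=O)OC(C)(C)OC1=O | intermediate (not isolated)
4 | methyl 3-oxohexadecanoate | CCCCCCCCCCCCCC(=O)CC(=O)OC | intermediate
5 | methyl 3,5-dioxohexanoate | COC(=O)CC(=O)CC(C)=O | starting material
6 | methyl 3,5,7,9-tetraoxodocosanoate (keto form drawn; enol tautomers expected) | CCCCCCCCCCCCCC(=O)CC(=O)CC(=O)CC(=O)CC(=O)OC | intermediate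
7 | 1-(2,4,6-trihydroxyphenyl)hexadecane-1,3-dione | CCCCCCCCCCCCCC(=O)CC(=O)c1c(O)cc(O)cc1O | intermediate
8 | 2,5,7-trihydroxy-2-tridecylchroman-4-one (racemic hemiketal) | CCCCCCCCCCCCCC1(O)CC(=O)c2c(O)cc(O)cc2O1 | intermediate (not isolated)
9 | 5,7-dihydroxy-2-tridecyl-4H-chromen-4-one | CCCCCCCCCCCCCc1cc(=O)c2c(O)cc(O)cc2o1 | target

Total step count: 4
Longest linear sequence: 4 steps (1 → 4 → 6 → 7 → 9); 5 enters at step 2.

**Steps most likely to fail**

1. Step 2. Proton transfer from the C4 methylene of the enolate of 4 to the strongly basic trianion, or slow addition to an ester that is conjugated with an enolate, would return both partners unchanged.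
Fallback: it sets out from 1 and forms the chain bond C5–C6 instead of C6–C7. C-acylation of the lithium enolate of acetone (2.2 equiv, LDA, THF, −78 °C) with 1 should give heptadecane-2,4-dione F1. Its dilithio dianion (LDA, 2 equiv, THF, 0 °C; kinetic deprotonation at the terminal methyl, used in twofold amount so that one equivalent serves as base) is then acylated by the lithium salt of dimethyl 3-oxoglutarate. The attack goes to the ester arm that is not conjugated with the enolate, and acidic work-up brings the sequence back to the route at 6.

2. Step 3. Aldol closures with dehydration to resorcinol-type isomers, lactonization to a 4-hydroxy-2-pyranone on acidification, or retro-Claisen cleavage of the poly-β-carbonyl chain by hydroxide may compete with the Claisen closure.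
Fallback: it sets out from 4 and comes back to the route at 9. Thermal Mentzer condensation of 4 with phloroglucinol (neat or in diphenyl ether, about 240 °C, methanol and water distilled off) uses a purchased arene instead of building it. It forms C4–C4a and O1–C2 of the chromone in one operation and makes no new compound (F0).

3. Step 1. O-acylation or double acylation of Meldrum's acid, or decomposition of the acyl derivative before methanolysis, would cut the supply of 4.
Fallback: it sets out from 1 and comes back to the route at 4. Crossed Claisen condensation of 1 with the lithium enolate of methyl acetate (2.1 equiv, LDA, THF, −78 °C) gives the β-keto ester directly and makes no new compound (F0).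

Step 4 is expected to be the most reliable transformation and is therefore not listed.

**Further compounds**
F1 | step 2 | heptadecane-2,4-dione | CCCCCCCCCCCCCC(=O)CC(C)=O
F0 | step 3 | none | none
F0 | step 1 | none | none
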